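When I reread these runs, I wanted one figure per flask: the clock of the substrate, minus the natural logarithm of the fraction of its charge still unturned. With a rate proportional to substrate, flasks of equal partner charge open on one clock, while little of the partner has turned.

| flask | substrate | coupling partner | time |
|---|---|---|---|
| alpha | 0.100 M | 0.200 M |  |
| epsilon | 0.200 M | 0.200 M |  |
| zeta | 0.460 M | 0.200 M | 34 min |

| run | time / min | [product] / M |
|---|---|---|
| alpha run | 2.6 | 0.0141 |
| alpha run | 7.8 | 0.0324 |
| alpha run | 15 | 0.0490 |
| alpha run | 24 | 0.0601 |
| alpha run | 34 | 0.0675 |
| epsilon run | 2.6 | 0.0266 |
| epsilon run | 7.8 | 0.0584 |
| epsilon run | 15 | 0.0824 |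
| epsilon run | 24 | 0.0986 |
| epsilon run | 34 | 0.1103 |

(scatter of a reading: 5 × 10⁻⁴ M)

- how the opening rate goes with [substrate] round the charge of the alpha run: the exponent of the rate at two percent of substrate gone to product (one fixed amount of product, the same in the runs compared)
- product in the zeta run at 34 min, as a share of the substrate charged

- Overall: substrate + coupling partner -> product.
- Constant volume, constant temperature.
- The analysis sees a species whether free or bound.
- An order is taken over about fifteen percent of the charge, up and down.

I went through the settings in turn. By hand, doubling the substrate charge at order one leaves the opening clock unmoved. At 2.6 min the clock read 0.152 in alpha and 0.143 in epsilon, so I took an order near one.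

Time parted them. At 34 min alpha read 1.12 and epsilon read 0.802, less than alpha, while alpha had turned 33.8% of its partner charge into product and epsilon 55.1%. So I computed only the correction: the drop, the clock lost at that time per fraction of the partner charge turned, 1.51.

The partner charge I could not judge, since alpha, epsilon and zeta share 0.200 M. In zeta the partner is the limiting reagent, its charge being less than the substrate's. I tried 35.0% of the zeta substrate, which is 80.5% of the partner charge. That share needs a clock of 0.431, and the drop gives 0.420, so I committed to about 35.0%.

The forecast gave 0.97 and 36.5%, its share above mine, noting “At equal product, the later run is slower.”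

The flask gave 1.0 and 33.5%, and the forecast stood within its margins.

    2 coupling partner ⇌ reagent dimer, settled at all times (1.930 /M)
    substrate + reagent dimer → product + coupling partner (1.830 /M/min)
    coupling partner → lost reagent (0.01218 /min)

In alpha and epsilon product came from substrate and the reagent dimer, while the coupling partner also went to lost reagent with a constant of 0.0122 /min. Later the clock reached 0.693 at 15.9 min in alpha and 24.9 min in epsilon, and in zeta, with product at 77.2% of the partner charge, it read 0.408 at 34 min, against 0.471 from the drop.

All runs are calculated for an exercise; the scatter is artificial.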